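You have a closed, stirred vessel in which solid substrate dissolves to starting material. The list of suspects has partner going to target, to second product, to third product and to self-condensation product.

| setting | Wednesday's | Saturday's | flask |
|---|---|---|---|
| solid substrate | 0.10 M | 0.10 M | 0.10 M |
| partner | 0.13 M | 0.13 M | 0.130 M |
| second substrate | 0.50 M | 0.50 M | 0.500 M |
| third substrate | 0.50 M | 0.50 M | 0.500 M |
| temperature | 20 °C | 26 °C | 20 °C |
| remark | the very flask that is asked about, followed so far | run made earlier |  |
| time |  |  | 3.0 d |

| run | time / h | target / % | solid substrate / % |
|---|---|---|---|
| Wednesday's | 15.0 | 12.0 | 20.5 |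
| Wednesday's | 30.0 | 12.5 | 5.3 |
| Wednesday's | 40.0 | 12.6 | 3.3 |
| Wednesday's | 60.0 | 12.9 | 2.7 |
| Saturday's | 15.0 | 8.4 | 22.7 |
| Saturday's | 30.0 | 8.8 | 9.1 |
| Saturday's | 40.0 | 9.1 | 7.1 |
| Saturday's | 60.0 | 7.9 | 6.2 |

(scatter of a reading: 0.3 percentage points)

- as a solid, counted per litre of solution: solid substrate
- removed target is counted in
- the earlier runs were read with a standard deviation of 0.3 percentage points
- on the list of suspects stand: 2 partner -> self-condensation product; starting material + partner -> target; solid substrate <-> starting material; second substrate + partner -> second product; third substrate + partner -> third product
- at the start none of the solid substrate is in solution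
- additions bring no volume worth counting

- north-west: at 3.0 d take out 90% of the target then present, then wait 6.0 d
- north-east: at 3.0 d add partner, 50.0% of the amount charged, then wait 6.0 d
- east: change nothing and wait 6.0 d more
- south: at 3.0 d raise the temperature by 10 K, then wait 6.0 d

* target, in percent of the solid substrate first charged, at 3.0 d
* which option adds most target ("none" when 2 percentage points or less is all one gets) (north-west / north-east / east / south / none)
* target present, with what was taken out counted in, in percent of the solid substrate first charged, after north-west
* target present, with what was taken out counted in, in percent of the solid substrate first charged, after east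

Turn the choice round. Under north-east, fresh partner enters the flask. For the answer "none" to be right, that partner would have to make 2 percentage points of target or less, so the share of it ending as target could not exceed

  s = 2 points × c(solid substrate) / (50.0% × c(partner)) = 3.08%

Now read the same share from Wednesday's run:

  Y = 12.9% × 0.10 M / 0.13 M = 9.92%

Call Y the partner yield, the target made per partner charged. Between 30.0 h and 60.0 h Wednesday's target rose 0.4 points, against a scatter of 0.3 points. By difference, the readings at 60.0 h put 84.4% of the solid charged as dissolved but unreacted, more than the target. So I reckon partner is the limiting reagent. Y stands 3.22 times above s. If added partner merely matched Y, north-east would give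

  gain = Y × 50.0% × c(partner) / c(solid substrate) = 6.5 points

The forecast says 13% at 3.0 d, 13.4% after north-west, 13.4% after east, and north-east as best, holding that “the stall comes from partner running out”.

The flask gives 12.6%, then 12.6% after north-west and 12.6% after east. Best is north-east, adding 23 points, while south adds 0 points.

    2 partner → self-condensation product (k = 1.60 M⁻¹ h⁻¹, Ea = 76.0 kJ mol⁻¹)
    starting material + partner → target (k = 2.00 M⁻¹ h⁻¹, Ea = 73.0 kJ mol⁻¹)
    solid substrate ⇌ starting material, rate k3*(cs3 - [starting material]) while solid is left; crystals form when [starting material] > cs3 (solubility = 0.0850 M, k = 0.120 h⁻¹)
    second substrate + partner → second product (k = 0.240 M⁻¹ h⁻¹, Ea = 84.0 kJ mol⁻¹)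
    third substrate + partner → third product (k = 0.140 M⁻¹ h⁻¹, Ea = 59.0 kJ mol⁻¹)
    (constants at 20 °C)

In this flask partner stands at 0% at 72.0 h, and a longer wait leaves the target where it is. Under north-east the added partner puts 35.6% of itself into target, more than the 9.92% of Y. In the neighbour with 0.025 M of solid substrate and the same partner, the carried Y gives 51.6% of that solid. That neighbour ends with partner at 0% and starting material at 64.3%, its own Y at 6.86%, and its target at 35.7%.

The numbers in the tables are calculated with made-up constants; noise was put on by code.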